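## The problem

Compound 20, 2-(3,5-dihydroxy-4-methoxyphenyl)-3,5,7-trihydroxy-8-methoxy-4H-chromen-4-one, is a flat flavonol with no stereocentre, so the task is one of placing and telling apart seven oxygens, not of stereocontrol. Ring A carries oxygen at C5, C7, C8 and C8a and is acylated at C4a; because the C5 and C8a oxygens both flank C4a, ring C could close through either, and the wrong one gives the 6-methoxy isomer. Only the C8 and C4' oxygens are methyl ethers; the other five must be freed at the end without touching these two, which excludes Lewis-acid demethylation. The C3 oxygen lies between the C4 carbonyl and C2 and is usually added late by oxidising an enone or enolate, yet the chalcone epoxidation route (Algar–Flynn–Oyamada) tends to give aurones when the position next to the acyl group, here C5, is substituted. Intermediates will hold methoxymethyl (MOM) acetals, benzyl ethers, a diazoketone and finally a free polyphenol, none of which tolerates rough treatment. The enabling feature is that C3 is bonded to oxygen, to the C4 carbonyl and to C2, which is the pattern of a keto-carbene carbon: it first accepts an oxygen nucleophile and then, as an enolate, a carbon electrophile. C2 is then simply the carbonyl carbon of a ring B benzaldehyde. The two stereocentres such a coupling creates are erased before the target, so neither needs control.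

## Retrosynthesis

**20 from 19.** The hydroxyls at C3, C5, C3' and C5' are disconnected as benzyl ethers, so that 20 comes from 3,5-bis(benzyloxy)-2-[3,5-bis(benzyloxy)-4-methoxyphenyl]-7-hydroxy-8-methoxy-4H-chromen-4-one 19 by hydrogenolysis. Methyl masks could not be told from the two ethers that must stay, and silyl ethers would not survive the organolithium and acid steps. Compound 19 is no smaller, but it moves the sensitive polyphenol into the last flask. The forward step must cleave four benzyl–oxygen bonds without saturating C2=C3.

**19 from 17.** Ring C is opened at O1–C2 together with the C2=C3 double bond, leading back to the 2-benzyloxy-1,3-diketone 17. In 17 the C8a and C7 oxygens are MOM ethers and the C5 oxygen is a benzyl ether. The neighbouring cut, oxidative closure of a chalcone, is kept as a fallback; the diketone condensation is preferred because it is redox-neutral and needs only acid. The same acid removes both MOM groups and gives the dihydroxy diketone 18 in the flask. Only the C8a hydroxyl of 18 is both free and ortho to the acyl group, so the protecting groups decide the direction of closure; the freed C7 hydroxyl is para to C4a and cannot cyclise. The forward step needs acetal cleavage and cyclodehydration to outrun cleavage of the diketone.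

**17 from 16.** No skeletal bond is cut. The C2 carbonyl is taken back to a carbinol, giving the β-hydroxy-α-benzyloxy ketone 16, the form in which an aldehyde delivers C2. This avoids acylating a crowded α-alkoxy ketone enolate with a ring B acid derivative. The forward step is a mild alcohol oxidation.

**16 from 9, 14 and 13.** This is the key disconnection: C3–O and C2–C3 are cut together, leaving the ring A diazoketone 9, benzyl alcohol 14 and the ring B aldehyde 13. The stepwise neighbour (prepare the α-benzyloxy ketone, then run an aldol) is kept as the fallback. The three-component version forms the C3–O bond next to the C4 carbonyl and the carbon–carbon bond in one operation, and no enone oxidation is needed. The precursors are far simpler than 16.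

- The forward reaction must let intermolecular capture by the oxygen donor, then by the aldehyde, outrun two things: protonation and attack of the ortho ether oxygens on the carbene.
- An ortho MOM or benzyl ether does not in itself prevent the second; both can form five-membered oxonium ylides that rearrange.
- The benzyl alcohol is therefore delivered as Ti(OCH2Ph)4 15, made in the flask from 14. This gives a high concentration of donor oxygens, leaves no O–H proton to shift, and activates the aldehyde on the same metal.
- Ti(OiPr)4 left as such would itself donate isopropoxide to the carbene and leave an ether at C3 that hydrogenolysis cannot remove, so every isopropoxide is exchanged first.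

**9 from 7.** The C3–N bond is cut: diazo transfer to the methyl ketone 7 through its trifluoroacetyl derivative 8. The neighbouring route, acid chloride plus a diazomethane reagent, would need activation of a doubly ortho-substituted benzoic acid next to an acid-labile MOM ether. The ketone route uses only base and an azide. Ketone 7 has one enolisable side, so no regiochemical question arises.

**7 from 5.** The C4–C4a bond is cut to the aryllithium 6 and an acetyl Weinreb amide. Arene 5 has a mirror plane through the methoxy carbon and the benzyloxy carbon. Its two ring hydrogens are therefore equivalent, each flanked by a MOM ether and the benzyl ether, and the regiochemistry of metalation is fixed by symmetry. This is why the C7 oxygen is a MOM ether and not a benzyl ether: with benzyl there, the two hydrogens would differ and the base would have to choose. Friedel–Crafts acylation would neither tolerate the acetals nor choose a site.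

**5 from 1.** Three carbon–oxygen bonds are cut in turn:

- the benzyl ether of 5, back to phenol 4;
- the aryl C–O bond of 4, back to the C–H of 2 through boronate 3;
- the two MOM ethers of 2, back to 2-methoxybenzene-1,3-diol 1.

Compound 1 already holds the future C8 methoxy between the future C8a and C7 oxygens. A Baeyer–Villiger route from a benzaldehyde would need two more steps. The borylation must select the only C–H of 2 that has no ortho substituent.

**13 from 10.** Functional-group changes only: aldehyde 13 from alcohol 12, ester 11 and 3,5-dihydroxy-4-methoxybenzoic acid 10, which carries the ring B methoxy group from the start.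

## Roads not taken

**Alternative 1:** The cut removes O1–C8a, C4–C4a and O1–C2 at once.

- *Forward step:* CsF releases an aryne from 3,5-bis(benzyloxy)-2-(trimethylsilyl)phenyl trifluoromethanesulfonate A2. The carboxylate of 3-[3,5-bis(benzyloxy)-4-methoxyphenyl]prop-2-ynoic acid A3 adds at the aryne carbon remote from the neighbouring benzyloxy group, and the aryl anion then attacks the carboxyl carbon. The freed phenoxide closes onto the ynone to give 5,7-bis(benzyloxy)-2-[3,5-bis(benzyloxy)-4-methoxyphenyl]chromen-4-one A1.
- *Merits:* three bonds and ring C form in one flask, with the aryne regiochemistry steered by the adjacent alkoxy group. Acid A3 lies close to aldehyde 13, from which an alkyne homologation and a carboxylation would lead to it.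
- *Weak points:* A1 lacks both the C3 oxygen and the C8 methoxy. A late oxygenation of ring A would have to tell C8 from C6, and both are flanked by oxygenated carbons. Putting the methoxy on the aryne instead would place alkoxy groups beside both aryne carbons and lose the steering. A2 is itself several steps from commerce, and 5-exo closure of the ynone derived from A3 competes.
- *Comparison:* this road reaches the flavone skeleton of A1 in fewer operations than the chosen plan, which spends five steps on 9. The chosen plan has every oxygen in place, at the right oxidation level, before ring C closes.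

**Alternative 2:** The cut is O1–C8a alone, with C8a a C–H carbon in the precursor.

- *Forward step:* anodic oxidation, in buffered methanol, of the para-methoxyphenol unit of 2-(benzyloxy)-1-[4-(benzyloxy)-2-hydroxy-5-methoxyphenyl]-3-[3,5-bis(benzyloxy)-4-methoxyphenyl]propane-1,3-dione A5 gives the quinone monoketal 2-(benzyloxy)-1-[4-(benzyloxy)-3,3-dimethoxy-6-oxocyclohexa-1,4-dien-1-yl]-3-[3,5-bis(benzyloxy)-4-methoxyphenyl]propane-1,3-dione A6. The enol oxygen adds to C8a, and loss of methanol rearomatises to 3,7-bis(benzyloxy)-2-[3,5-bis(benzyloxy)-4-methoxyphenyl]-5-hydroxy-8-methoxychromen-4-one A4.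
- *Merits:* no C8a oxygen has to be carried or differentiated, the C5 hydroxyl emerges free, and ring A needs one oxygen fewer at the start. Hydrogenolysis of A4 alone would then give 20. In these respects this road is better than the chosen plan.
- *Weak points:* A5 contains a trialkoxy ring B, four benzyl ethers and an enolisable diketone, all oxidisable. In A6 methanol and the enol carbon compete with the enol oxygen for C8a. A5 still has to be built with the C3 oxygen in place, so the hardest bond set is not addressed.
- *Comparison:* the chosen plan sets against this a ring closure (phenol onto a 1,3-diketone) that is among the most reliable in flavonoid chemistry. Its uncertain step is placed early, on an open chain, whereas the electrolysis leading to A4 comes late.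

**Alternative 3:** The cut removes C4a–C4, C4–C3 and O1–C2.

- *Forward step:* PdCl2(PPh3)2 in diethylamine supplies zerovalent palladium, which inserts into the C–I bond of 3,5-bis(benzyloxy)-2-iodo-6-methoxyphenol A8. Carbon monoxide A10 gives the acylpalladium species, which couples with 1,3-bis(benzyloxy)-5-ethynyl-2-methoxybenzene A9. The amine then promotes 6-endo addition of the phenol to the ynone, giving 5,7-bis(benzyloxy)-2-[3,5-bis(benzyloxy)-4-methoxyphenyl]-8-methoxychromen-4-one A7.
- *Merits:* the reaction type is well established for flavones, it is convergent, the C8 methoxy is in place, alkyne A9 is one homologation away from aldehyde 13, and the step count is likely lower than that of the chosen plan.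
- *Weak points:* A8 is a very electron-rich iodide flanked by two oxygens, so insertion of A10 may lose to direct alkynylation by A9. 5-Exo closure competes. Making A8 needs an iodination that must choose between the position ortho and the position para to the phenol. A7 has no C3 oxygen, so an enone or enolate oxidation would have to be run late on a molecule with four benzylic ethers and two electron-rich rings.
- *Comparison:* this road is the strongest rival. The chosen plan answers with a C3 oxygen present from the moment C3 is bonded, ring A regiochemistry fixed by symmetry, and no need for A10, a toxic gas handled under pressure.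

Key step: step 9

## Route

Remark: 16 is expected as a racemate and as a mixture of two diastereomers; the (2R*,3S*) isomer is drawn and the mixture is carried on, because both centres are erased in steps 10 and 11.

Step 1
Reactants: 1 2-methoxybenzene-1,3-diol
Product: 2 2-methoxy-1,3-bis(methoxymethoxy)benzene
Conditions: MOMCl, iPr2NEt, CH2Cl2, 0 °C to rt
Reagents that add atoms: chloromethyl methyl ether, COCCl
Why: Base-mediated O-alkylation of both phenols (MOM protection). The acetals later direct metalation and are removed by the acid that closes ring C.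

Step 2
Reactants: 2 2-methoxy-1,3-bis(methoxymethoxy)benzene
Product: 4 4-methoxy-3,5-bis(methoxymethoxy)phenol, via aryl pinacolboronate 3 (not isolated)
Conditions: [Ir(OMe)(cod)]2 (cat.), 4,4'-di-tert-butyl-2,2'-bipyridine, B2pin2 (0.6 equiv), THF, 80 °C; then aq NaOH, H2O2, 0 °C
Reagents that add atoms: bis(pinacolato)diboron, CC1(C)OB(OC1(C)C)B1OC(C)(C)C(C)(C)O1 (boron of 3); hydrogen peroxide, OO
Why: Iridium-catalysed C–H borylation is governed by sterics and should take the only C–H of 2 without an ortho substituent. Oxidation of the C–B bond in the same flask then gives the phenol (one-pot borylation–oxidation).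

Step 3
Reactants: 4 4-methoxy-3,5-bis(methoxymethoxy)phenol
Product: 5 5-(benzyloxy)-2-methoxy-1,3-bis(methoxymethoxy)benzene
Conditions: BnBr, K2CO3, DMF, rt
Reagents that add atoms: benzyl bromide, BrCc1ccccc1
Why: Williamson ether synthesis on an unhindered phenoxide. The benzyl ether keeps the future C5 oxygen masked through the acid step.

Step 4
Reactants: 5 5-(benzyloxy)-2-methoxy-1,3-bis(methoxymethoxy)benzene
Product: 7 1-[6-(benzyloxy)-3-methoxy-2,4-bis(methoxymethoxy)phenyl]ethan-1-one, via aryllithium 6 (not isolated)
Conditions: n-BuLi, THF, 0 °C; then MeC(O)N(OMe)Me, −78 °C to 0 °C; aq NH4Cl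
Reagents that add atoms: n-butyllithium, [Li]CCCC (lithium of 6); N-methoxy-N-methylacetamide, CC(=O)N(C)OC
Why: Directed ortho-metalation at a position flanked by a MOM ether and a benzyl ether; the two ring hydrogens of 5 are equivalent by symmetry, so one isomer should result. The Weinreb amide stops at the ketone through its chelated tetrahedral adduct.

Step 5
Reactants: 7 1-[6-(benzyloxy)-3-methoxy-2,4-bis(methoxymethoxy)phenyl]ethan-1-one
Product: 9 1-[6-(benzyloxy)-3-methoxy-2,4-bis(methoxymethoxy)phenyl]-2-diazoethan-1-one, via trifluoroacetyl diketone 8 (not isolated)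
Conditions: LiN(SiMe3)2, THF, −78 °C; CF3CO2CH2CF3; aq NH4Cl; then 4-acetamidobenzenesulfonyl azide, Et3N, H2O (1 equiv), MeCN, rt
Reagents that add atoms: 2,2,2-trifluoroethyl trifluoroacetate, O=C(OCC(F)(F)F)C(F)(F)F (trifluoroacetyl of 8); 4-acetamidobenzenesulfonyl azide, CC(=O)Nc1ccc(cc1)S(=O)(=O)N=[N+]=[N-]
Why: Detrifluoroacetylative diazo transfer: Claisen-type trifluoroacetylation activates the methyl group, and the sulfonyl azide then transfers N2 with loss of the trifluoroacetyl group as a sulfonamide. Only base is used, so the acetals and the benzyl ether are safe.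

Step 6
Reactants: 10 3,5-dihydroxy-4-methoxybenzoic acid
Product: 11 benzyl 3,5-bis(benzyloxy)-4-methoxybenzoate
Conditions: BnBr, K2CO3, DMF, 60 °C
Reagents that add atoms: benzyl bromide, BrCc1ccccc1
Why: Exhaustive O-alkylation of both phenoxides and the carboxylate (Williamson type).

Step 7
Reactants: 11 benzyl 3,5-bis(benzyloxy)-4-methoxybenzoate
Product: 12 [3,5-bis(benzyloxy)-4-methoxyphenyl]methanol
Conditions: LiAlH4, THF, 0 °C; aq NaOH work-up
Reagents that add atoms: none
Why: Hydride reduction of the ester to the primary alcohol; aryl benzyl ethers are inert to LiAlH4.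

Step 8
Reactants: 12 [3,5-bis(benzyloxy)-4-methoxyphenyl]methanol
Product: 13 3,5-bis(benzyloxy)-4-methoxybenzaldehyde
Conditions: MnO2, CH2Cl2, rt
Reagents that add atoms: none
Why: MnO2 oxidises benzylic alcohols selectively and stops at the aldehyde.

Step 9
Reactants: 9 1-[6-(benzyloxy)-3-methoxy-2,4-bis(methoxymethoxy)phenyl]-2-diazoethan-1-one; 14 benzyl alcohol; 13 3,5-bis(benzyloxy)-4-methoxybenzaldehyde
Product: 16 rac-(2R,3S)-2-(benzyloxy)-1-[6-(benzyloxy)-3-methoxy-2,4-bis(methoxymethoxy)phenyl]-3-[3,5-bis(benzyloxy)-4-methoxyphenyl]-3-hydroxypropan-1-one (other diastereomer also acceptable), via titanium tetrabenzyloxide 15 (not isolated)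
Conditions: Ti(OiPr)4 (1.3 equiv), 14 (5.5 equiv), toluene, iPrOH stripped under reduced pressure; then 13 (1.3 equiv), Rh2(OAc)4 (2 mol %), CH2Cl2, 40 °C, 9 added over 4 h; aq potassium sodium tartrate
Reagents that add atoms: titanium tetraisopropoxide, CC(C)O[Ti](OC(C)C)(OC(C)C)OC(C)C (titanium of 15 only)
Why: Rh2(OAc)4 expels nitrogen from 9 and gives an electrophilic rhodium carbene at the future C3. A benzyloxide oxygen of 15 adds to it, and the titanium-bound oxonium ylide that results is in effect an α-benzyloxy titanium enolate; the donor has no O–H, so the 1,2-proton shift that would end in plain insertion has no proton to move. The enolate carbon then adds to aldehyde 13 held on the Lewis-acidic titanium (aldol-type step through a closed six-membered transition state), which forms C2–C3, and aqueous work-up releases 16. The closest known reaction type is the dirhodium-catalysed three-component coupling of diazo carbonyl compounds with alcohols or titanium alkoxides and aldehydes through trapped oxonium ylides. No ring is closed. The two new stereocentres are set only by the geometry of the aldol transition state; the product is racemic, any diastereomer mixture is acceptable, and both centres vanish in steps 10 and 11. The selectivity needed is intermolecular capture by benzyloxide ahead of attack by the ortho ether oxygens (five-membered oxonium ylide, then 1,2-shift), of carbonyl ylide formation with free aldehyde and of carbene dimerisation; it rests on the high concentration of Ti–O donors, the binding of the aldehyde oxygen to titanium, slow addition of 9, and the out-of-plane twist of the doubly ortho-substituted aroyl group, which holds the carbene carbon away from the in-plane ortho oxygens. Exchanging every isopropoxide for benzyloxide beforehand ensures that no isopropoxy group, which could not be removed later, reaches C3.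

Step 10
Reactants: 16 rac-(2R,3S)-2-(benzyloxy)-1-[6-(benzyloxy)-3-methoxy-2,4-bis(methoxymethoxy)phenyl]-3-[3,5-bis(benzyloxy)-4-methoxyphenyl]-3-hydroxypropan-1-one
Product: 17 2-(benzyloxy)-1-[6-(benzyloxy)-3-methoxy-2,4-bis(methoxymethoxy)phenyl]-3-[3,5-bis(benzyloxy)-4-methoxyphenyl]propane-1,3-dione (racemic, enolisable at C2)
Conditions: Dess–Martin periodinane, NaHCO3, CH2Cl2, 0 °C to rt
Reagents that add atoms: none
Why: Dess–Martin oxidation of a secondary benzylic carbinol under buffered, near-neutral conditions that spare the acetals. The carbinol stereocentre is erased and the remaining one becomes enolisable.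

Step 11
Reactants: 17 2-(benzyloxy)-1-[6-(benzyloxy)-3-methoxy-2,4-bis(methoxymethoxy)phenyl]-3-[3,5-bis(benzyloxy)-4-methoxyphenyl]propane-1,3-dione
Product: 19 3,5-bis(benzyloxy)-2-[3,5-bis(benzyloxy)-4-methoxyphenyl]-7-hydroxy-8-methoxy-4H-chromen-4-one, via dihydroxy diketone 18 (not isolated)
Conditions: HCl, MeOH/THF, 50 °C
Reagents that add atoms: none
Why: Acid-catalysed acetal cleavage frees the C8a and C7 hydroxyls. The C8a hydroxyl, the only free one ortho to the acyl group, then adds to the ring B carbonyl, and water is lost (cyclodehydration of an o-hydroxyaryl 1,3-diketone, as in the last stage of a Baker–Venkataraman flavone synthesis). The C5 benzyl ether blocks closure in the other direction.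

Step 12
Reactants: 19 3,5-bis(benzyloxy)-2-[3,5-bis(benzyloxy)-4-methoxyphenyl]-7-hydroxy-8-methoxy-4H-chromen-4-one
Product: 20 2-(3,5-dihydroxy-4-methoxyphenyl)-3,5,7-trihydroxy-8-methoxy-4H-chromen-4-one
Conditions: H2 (1 atm), Pd/C, THF/MeOH, rt
Reagents that add atoms: none
Why: Catalytic hydrogenolysis of three aryl benzyl ethers and the C3 enol benzyl ether. Methyl ethers are inert, and the conjugated, hydrogen-bonded pyranone double bond of flavonols normally survives these conditions.

## Compound list

1 | 2-methoxybenzene-1,3-diol | COc1c(O)cccc1O | starting material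
2 | 2-methoxy-1,3-bis(methoxymethoxy)benzene | COCOc1cccc(OCOC)c1OC | intermediate
3 | 2-[4-methoxy-3,5-bis(methoxymethoxy)phenyl]-4,4,5,5-tetramethyl-1,3,2-dioxaborolane | COCOc1cc(cc(OCOC)c1OC)B1OC(C)(C)C(C)(C)O1 | intermediate (not isolated)
4 | 4-methoxy-3,5-bis(methoxymethoxy)phenol | COCOc1cc(O)cc(OCOC)c1OC | intermediate
5 | 5-(benzyloxy)-2-methoxy-1,3-bis(methoxymethoxy)benzene | COCOc1cc(OCc2ccccc2)cc(OCOC)c1OC | intermediate
6 | [6-(benzyloxy)-3-methoxy-2,4-bis(methoxymethoxy)phenyl]lithium | [Li]c1c(OCc2ccccc2)cc(OCOC)c(OC)c1OCOC | intermediate (not isolated)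
7 | 1-[6-(benzyloxy)-3-methoxy-2,4-bis(methoxymethoxy)phenyl]ethan-1-one | CC(=O)c1c(OCc2ccccc2)cc(OCOC)c(OC)c1OCOC | intermediate
8 | 1-[6-(benzyloxy)-3-methoxy-2,4-bis(methoxymethoxy)phenyl]-4,4,4-trifluorobutane-1,3-dione | O=C(CC(=O)C(F)(F)F)c1c(OCc2ccccc2)cc(OCOC)c(OC)c1OCOC | intermediate (not isolated)
9 | 1-[6-(benzyloxy)-3-methoxy-2,4-bis(methoxymethoxy)phenyl]-2-diazoethan-1-one | [N-]=[N+]=CC(=O)c1c(OCc2ccccc2)cc(OCOC)c(OC)c1OCOC | intermediate
10 | 3,5-dihydroxy-4-methoxybenzoic acid | COc1c(O)cc(cc1O)C(=O)O | starting material
11 | benzyl 3,5-bis(benzyloxy)-4-methoxybenzoate | COc1c(OCc2ccccc2)cc(cc1OCc1ccccc1)C(=O)OCc1ccccc1 | intermediate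
12 | [3,5-bis(benzyloxy)-4-methoxyphenyl]methanol | COc1c(OCc2ccccc2)cc(CO)cc1OCc1ccccc1 | intermediate
13 | 3,5-bis(benzyloxy)-4-methoxybenzaldehyde | COc1c(OCc2ccccc2)cc(C=O)cc1OCc1ccccc1 | intermediate
14 | benzyl alcohol | OCc1ccccc1 | starting material
15 | titanium tetrabenzyloxide, Ti(OCH2Ph)4 | C(O[Ti](OCc1ccccc1)(OCc1ccccc1)OCc1ccccc1)c1ccccc1 | intermediate (not isolated)
16 | rac-(2R,3S)-2-(benzyloxy)-1-[6-(benzyloxy)-3-methoxy-2,4-bis(methoxymethoxy)phenyl]-3-[3,5-bis(benzyloxy)-4-methoxyphenyl]-3-hydroxypropan-1-one | COCOc1c(OC)c(OCOC)cc(OCc2ccccc2)c1C(=O)[C@H](OCc1ccccc1)[C@@H](O)c1cc(OCc2ccccc2)c(OC)c(OCc2ccccc2)c1 | intermediate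
17 | 2-(benzyloxy)-1-[6-(benzyloxy)-3-methoxy-2,4-bis(methoxymethoxy)phenyl]-3-[3,5-bis(benzyloxy)-4-methoxyphenyl]propane-1,3-dione (racemic) | COCOc1c(OC)c(OCOC)cc(OCc2ccccc2)c1C(=O)C(OCc1ccccc1)C(=O)c1cc(OCc2ccccc2)c(OC)c(OCc2ccccc2)c1 | intermediate
18 | 2-(benzyloxy)-1-[6-(benzyloxy)-2,4-dihydroxy-3-methoxyphenyl]-3-[3,5-bis(benzyloxy)-4-methoxyphenyl]propane-1,3-dione (racemic) | COc1c(O)cc(OCc2ccccc2)c(C(=O)C(OCc2ccccc2)C(=O)c2cc(OCc3ccccc3)c(OC)c(OCc3ccccc3)c2)c1O | intermediate (not isolated)
19 | 3,5-bis(benzyloxy)-2-[3,5-bis(benzyloxy)-4-methoxyphenyl]-7-hydroxy-8-methoxy-4H-chromen-4-one | COc1c(O)cc(OCc2ccccc2)c2c1oc(-c1cc(OCc3ccccc3)c(OC)c(OCc3ccccc3)c1)c(OCc1ccccc1)c2=O | intermediate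
20 | 2-(3,5-dihydroxy-4-methoxyphenyl)-3,5,7-trihydroxy-8-methoxy-4H-chromen-4-one | COc1c(O)cc(-c2oc3c(OC)c(O)cc(O)c3c(=O)c2O)cc1O | target

## Step count and risks

Total: 12 steps. Longest linear sequence: 9 steps (steps 1–5 and 9–12); ring B aldehyde 13 is made in 3 steps in parallel.

**Step 9 (key step).** The most likely failure is capture of the carbene by an ortho ether oxygen. This would give a five-membered oxonium ylide, which would then undergo 1,2-shift of the benzyl or methoxymethyl group, faster than a titanium-bound benzyloxide can reach the carbene. Premature protonation of the enolate and carbene dimerisation are lesser losses. The fallback avoids the carbene. Arene 5 is lithiated as in step 4 (via 6) and acylated with N-methoxy-N-methyl-2-(benzyloxy)acetamide to give 2-(benzyloxy)-1-[6-(benzyloxy)-3-methoxy-2,4-bis(methoxymethoxy)phenyl]ethan-1-one F1. Its lithium enolate (LiN(SiMe3)2, THF, −78 °C) is then added to aldehyde 13 in an ordinary aldol reaction, which rejoins the route at 16. F1 is also what premature protonation in step 9 would leave, so that material can be sent down the same path.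

**Step 4.** Two processes could compete with ortho-metalation and acylation. One is deprotonation of the benzylic CH2 of the benzyl ether at 0 °C, followed by Wittig-type rearrangement. The other is proton transfer from the acetamide to the hindered aryllithium, which returns 5. The fallback starts from 5. Bromination with N-bromosuccinimide (MeCN, 0 °C) should give a single isomer by symmetry, 1-(benzyloxy)-2-bromo-4-methoxy-3,5-bis(methoxymethoxy)benzene F2. Bromine–lithium exchange (n-BuLi, THF, −78 °C) and addition to acetaldehyde should give racemic 1-[6-(benzyloxy)-3-methoxy-2,4-bis(methoxymethoxy)phenyl]ethan-1-ol F3. Dess–Martin oxidation then returns to the route at 7.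

**Step 11.** Methanol may cleave the crowded 2-alkoxy-1,3-diketone (retro-Claisen fragmentation) before the phenol is unmasked and closes the ring. The fallback starts from 16 and never forms the diketone. Acid (HCl, MeOH/THF) should remove both acetals and dehydrate the carbinol to (Z)-2-(benzyloxy)-1-[6-(benzyloxy)-2,4-dihydroxy-3-methoxyphenyl]-3-[3,5-bis(benzyloxy)-4-methoxyphenyl]prop-2-en-1-one F4. Oxidative cyclisation of this 2'-hydroxychalcone with catalytic I2 in DMSO at 110 °C rejoins the route at 19.

**Step 12.** Hydrogen may saturate the C2=C3 bond, or cleavage of the hindered C3 and C5 benzyl ethers may stall on the poorly soluble polyphenol. The fallback treats 19 with BCl3 and pentamethylbenzene in CH2Cl2 at −78 °C, a Lewis-acid debenzylation in which the arene traps the benzyl cation. The low temperature should leave the two methyl ethers intact. It gives 20 directly, with no new intermediate.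

## Further compounds

F1 | step 9 | 2-(benzyloxy)-1-[6-(benzyloxy)-3-methoxy-2,4-bis(methoxymethoxy)phenyl]ethan-1-one | O=C(COCc1ccccc1)c1c(OCc2ccccc2)cc(OCOC)c(OC)c1OCOC
F2 | step 4 | 1-(benzyloxy)-2-bromo-4-methoxy-3,5-bis(methoxymethoxy)benzene | Brc1c(OCc2ccccc2)cc(OCOC)c(OC)c1OCOC
F3 | step 4 | 1-[6-(benzyloxy)-3-methoxy-2,4-bis(methoxymethoxy)phenyl]ethan-1-ol (racemic) | CC(O)c1c(OCc2ccccc2)cc(OCOC)c(OC)c1OCOC
F4 | step 11 | (Z)-2-(benzyloxy)-1-[6-(benzyloxy)-2,4-dihydroxy-3-methoxyphenyl]-3-[3,5-bis(benzyloxy)-4-methoxyphenyl]prop-2-en-1-one | COc1c(O)cc(OCc2ccccc2)c(C(=O)/C(OCc2ccccc2)=C/c2cc(OCc3ccccc3)c(OC)c(OCc3ccccc3)c2)c1O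
F0 | step 12 | none | none
A1 | alternative 1 | 5,7-bis(benzyloxy)-2-[3,5-bis(benzyloxy)-4-methoxyphenyl]chromen-4-one | O=c1cc(-c2cc(OCc3ccccc3)c(OC)c(OCc3ccccc3)c2)oc2cc(OCc3ccccc3)cc(OCc3ccccc3)c12
A2 | alternative 1 | 3,5-bis(benzyloxy)-2-(trimethylsilyl)phenyl trifluoromethanesulfonate | C[Si](C)(C)c1c(OS(=O)(=O)C(F)(F)F)cc(OCc2ccccc2)cc1OCc1ccccc1
A3 | alternative 1 | 3-[3,5-bis(benzyloxy)-4-methoxyphenyl]prop-2-ynoic acid | OC(=O)C#Cc1cc(OCc2ccccc2)c(OC)c(OCc2ccccc2)c1
A4 | alternative 2 | 3,7-bis(benzyloxy)-2-[3,5-bis(benzyloxy)-4-methoxyphenyl]-5-hydroxy-8-methoxychromen-4-one | COc1c(OCc2ccccc2)cc(O)c2c1oc(-c1cc(OCc3ccccc3)c(OC)c(OCc3ccccc3)c1)c(OCc1ccccc1)c2=O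
A5 | alternative 2 | 2-(benzyloxy)-1-[4-(benzyloxy)-2-hydroxy-5-methoxyphenyl]-3-[3,5-bis(benzyloxy)-4-methoxyphenyl]propane-1,3-dione | COc1cc(C(=O)C(OCc2ccccc2)C(=O)c2cc(OCc3ccccc3)c(OC)c(OCc3ccccc3)c2)c(O)cc1OCc1ccccc1
A6 | alternative 2 | 2-(benzyloxy)-1-[4-(benzyloxy)-3,3-dimethoxy-6-oxocyclohexa-1,4-dien-1-yl]-3-[3,5-bis(benzyloxy)-4-methoxyphenyl]propane-1,3-dione | COC1(OC)C=C(C(=O)C(OCc2ccccc2)C(=O)c2cc(OCc3ccccc3)c(OC)c(OCc3ccccc3)c2)C(=O)C=C1OCc1ccccc1
A7 | alternative 3 | 5,7-bis(benzyloxy)-2-[3,5-bis(benzyloxy)-4-methoxyphenyl]-8-methoxychromen-4-one | COc1c(OCc2ccccc2)cc(OCc2ccccc2)c2c1oc(-c1cc(OCc3ccccc3)c(OC)c(OCc3ccccc3)c1)cc2=O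
A8 | alternative 3 | 3,5-bis(benzyloxy)-2-iodo-6-methoxyphenol | COc1c(O)c(I)c(OCc2ccccc2)cc1OCc1ccccc1
A9 | alternative 3 | 1,3-bis(benzyloxy)-5-ethynyl-2-methoxybenzene | C#Cc1cc(OCc2ccccc2)c(OC)c(OCc2ccccc2)c1
A10 | alternative 3 | carbon monoxide | [C-]#[O+]
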